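Time bought little in the east run: from 5.00 min to 50.0 min its starting material moved by 1 percentage point, against a scatter of 0.5 points.

in all of them: starting material 0.071 M; free catalyst 7.1 mM
- east: second substrate 0.035 M (fed, over 8.0 s); partner 0.0852 M; run made earlier; the fed solution adds 0.50 times the starting volume
- south: second substrate 0.053 M (fed, over 8.0 s); partner 0.0852 M; run made earlier; the fed solution adds 0.50 times the starting volume
- south-west: second substrate 0.071 M (fed, over 8.0 s); partner 0.13 M; run made earlier; the fed solution adds 0.50 times the starting volume
- flask: second substrate 0.0710 M (fed, over 8.0 s); partner 0.0852 M; the fed solution adds 0.50 times the starting volume; time 1.5 h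

- east (time / min: starting material / %, target / %): 5.00: 21.9, 53.4; 15.0: 21.4, 53.1; 25.0: 21.4, 53.4; 40.0: 20.9, 53.5; 50.0: 20.9, 53.4
- south (time / min: starting material / %, target / %): 5.00: 22.3, 52.2; 15.0: 22.8, 52.1; 25.0: 22.8, 52.3; 40.0: 22.6, 53.3; 50.0: 21.9, 51.9
- south-west (time / min: starting material / %, target / %): 4.00: 4.9, 64.0; 8.00: 5.4, 64.6; 15.0: 5.3, 64.4; 30.0: 5.2, 64.1; 50.0: 5.0, 63.8

(standard deviation of a reading: 0.5 percentage points)

- amounts are per litre of the starting volume; all of the dose is in the solution fed
- the reaction counts as stopped when no species that holds the starting material changes by six tenths of a point or more over the second half of the time

* why nothing more happens at 1.5 h, or that something still does (forward and back rates have come level / the partner has run out first / no working catalyst is left / it is still moving / all of the starting material has reacted)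
* share of the starting material used up at 1.5 h
* target at 1.5 h, in percent of the starting material charged
* amount of target if the flask were left three thousand times as long, in percent of the starting material charged

I built the flask up in steps. First came just the main step, one partner for each starting material. The flask's partner charge is 1.20 equivalents, more than the starting material, so this step by itself would use up the starting material. But the east run, with the same partner charge, still read 20.9% of it at 50.0 min.

So I added a side path, first order in partner, and took the main step to run in proportion to c(partner) and c(starting material). Partner then cancels from the ratio of the two rates, and the balance integrates: partner spent = starting material used + w × ln(charge of starting material / what is left of it). I assumed that each run stops when its partner is used.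

| run | second substrate | mean starting material left | w |
|---|---|---|---|
| east | 0.035 M | 21.3% | 0.0190 M |
| south | 0.053 M | 22.5% | 0.0202 M |
| south-west | 0.071 M | 5.16% | 0.0211 M |

This w, the waste width, is the partner burned on the side per unit of that logarithm. It reads higher in the south-west run than in the east run, though those runs differ in partner as well as in second substrate, and I took the south-west value, whose second substrate charge matches the flask's.

One Newton step on the balance for the flask, starting from the south run's mean, gave my estimate of 23.3% of the starting material left, so I reckoned 76.7% used up. Last came the rest of the chemistry, which I took as one reading: the south-west run's readings put 0.677 of what reacted in the target. That made my estimate of the target 51.9%, and with the partner used I expected the same figure after a longer wait.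

The forecast said: no working catalyst is left, with 76.5% used up, 51.5% target and 51.5% in the long run. Its ground: “The natural reading is catalyst death.” My own answer differed: I held that the partner runs out first, and I reckoned 76.7% used up against the forecast's 76.5%.

The simulation gave: the partner has run out first, 76.8% used up, 51.8% target and 51.8% in the long run.

    partner + catalyst intermediate A → free catalyst + target (k = 44.0 L mol⁻¹ s⁻¹)
    target + free catalyst ⇌ isomer of the product + free catalyst, rate k2*[free catalyst]*[target] forward; the back reaction follows from the equilibrium constant (K = 0.470, k = 11.0 L mol⁻¹ s⁻¹)
    partner → decomposed reagent (k = 0.0160 s⁻¹)
    starting material + free catalyst ⇌ catalyst intermediate A (K = 7.10 L mol⁻¹, k = 360 L mol⁻¹ s⁻¹)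
    second substrate + free catalyst ⇌ catalyst intermediate B (K = 5.10 L mol⁻¹, k = 6.70 L mol⁻¹ s⁻¹)
    partner + catalyst intermediate B → free catalyst + second product (k = 1.60 L mol⁻¹ s⁻¹)

The flask had come to rest at 1.50 h: partner, the limiting reagent, stood at 0% of its charge, while free catalyst stood at 76.4% of the catalyst charged. Read back from the flask's end, the waste width is 0.0210 M. With 0.0211 M, the neighbour charged with 0.12 M of starting material reckons to 41.2% left on a first pass and 43.6% on a second; the simulation left 44% of it unbound. Ten times the time moves the flask's target by 0 points, leaving it at 51.8%.

Readings and results stem from a simulated flask for substances that don't exist.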